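**Retrosynthetic overview**
- The butenolide is unmasked last from a 3‑substituted furan: singlet‑oxygen [4+2] to the γ‑hydroxybutenolide, borohydride reduction with relactonisation, then desilylation.
- The (E)‑trisubstituted olefin bearing CH2OH comes from a Wittig reaction of a β‑silyloxy aldehyde with an α‑alkylated ester‑stabilised ylide, followed by i‑Bu2AlH reduction.
- The only stereocentre (S carbinol) is set by ketoreductase reduction of an achiral 3‑furyl β‑keto ester.
- The ylide side chain comes from dihydro‑β‑ionone: methyl ketone to terminal alkyne, Zr‑catalysed carboalumination with ethylene oxide trapping (E olefin), iodide, alkylation of Ph3P=CHCO2Et.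
- Ring order: no carbocycle is built; the cyclohexene and furan rings are bought, and the furan is turned into the butenolide ring at the end.

Assumption: the target is the S carbinol with both chain olefins E, as the SMILES encodes, and the three achiral starting materials are taken as commercially available.

**Step 1**
Reactants: 1 ethyl 3-(furan-3-yl)-3-oxopropanoate
Product: 2 ethyl (3S)-3-(furan-3-yl)-3-hydroxypropanoate
Conditions: (S)-selective ketoreductase (NADPH-dependent alcohol dehydrogenase, oxidoreductase class), NADP+ (cat.), i-PrOH (10 vol%), KH2PO4/K2HPO4 buffer pH 7.0, 30 °C, 24 h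
Reagents that add atoms: none
Why: Aryl β‑keto esters are standard ketoreductase substrates, and the enzyme delivers the cofactor hydride to one carbonyl face only (Prelog‑type enantioselective biocatalytic reduction with propan‑2‑ol cofactor recycling), which sets the single stereocentre as S.

**Step 2**
Reactants: 2 ethyl (3S)-3-(furan-3-yl)-3-hydroxypropanoate
Product: 3 ethyl (3S)-3-[(tert-butyldimethylsilyl)oxy]-3-(furan-3-yl)propanoate
Conditions: TBSCl, imidazole, DMF, rt
Reagents that add atoms: tert-butyldimethylsilyl chloride (TBSCl), CC(C)(C)[Si](C)(C)Cl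
Why: Standard silylation of a secondary alcohol gives a silyl ether that blocks retro‑aldol and β‑elimination pathways later, and the stereocentre is not touched.

**Step 3**
Reactants: 3 ethyl (3S)-3-[(tert-butyldimethylsilyl)oxy]-3-(furan-3-yl)propanoate
Product: 4 (3S)-3-[(tert-butyldimethylsilyl)oxy]-3-(furan-3-yl)propan-1-ol
Conditions: i-Bu2AlH (2.5 equiv), CH2Cl2, −78 to 0 °C; aq. potassium sodium tartrate
Reagents that add atoms: none
Why: Aluminium hydride reduction of the ester to the primary alcohol leaves the furan and silyl ether intact, and the stereocentre, being β to the ester, cannot epimerise.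

**Step 4**
Reactants: 4 (3S)-3-[(tert-butyldimethylsilyl)oxy]-3-(furan-3-yl)propan-1-ol
Product: 5 (3S)-3-[(tert-butyldimethylsilyl)oxy]-3-(furan-3-yl)propanal
Conditions: Dess–Martin periodinane, pyridine, CH2Cl2, 0 °C to rt
Reagents that add atoms: none
Why: Dess–Martin oxidation gives the aldehyde under buffered, near‑neutral conditions without over‑oxidation, and the β‑stereocentre is not enolisable.

**Step 5**
Reactants: 6 4-(2,6,6-trimethylcyclohex-1-en-1-yl)butan-2-one (dihydro-β-ionone)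
Product: 8 2-(but-3-yn-1-yl)-1,3,3-trimethylcyclohex-1-ene, via enol phosphate 7 (not isolated)
Conditions: LiN(i-Pr)2 (1.05 equiv), THF, −78 °C; ClP(O)(OEt)2, −78 °C to rt; then LiN(i-Pr)2 (2.3 equiv), THF, −78 °C to rt; aq. NH4Cl
Reagents that add atoms: none
Why: Negishi methyl‑ketone‑to‑alkyne sequence: kinetic enolisation at the methyl group, O‑phosphorylation, and base‑induced elimination of diethyl phosphate from the terminal enol phosphate, with the tetrasubstituted ring olefin as a spectator.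

**Step 6**
Reactants: 8 2-(but-3-yn-1-yl)-1,3,3-trimethylcyclohex-1-ene
Product: 11 (3E)-4-methyl-6-(2,6,6-trimethylcyclohex-1-en-1-yl)hex-3-en-1-ol, via alkenylalane 9 (not isolated), via lithium alkenylaluminate 10 (not isolated)
Conditions: Me3Al (2.0 equiv), Cp2ZrCl2 (0.25 equiv), CH2Cl2, 0 °C to rt, 12 h; evaporate, hexane/THF; n-BuLi (1.1 equiv), −78 to 0 °C; ethylene oxide (3 equiv), −78 °C to rt; cold 1 M HCl
Reagents that add atoms: trimethylaluminium, C[Al](C)C; ethylene oxide (oxirane), C1CO1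
Why: Zirconium‑catalysed syn‑carboalumination (Negishi) puts methyl on the internal and aluminium on the terminal alkyne carbon, which fixes the E trisubstituted olefin, and the more nucleophilic ate complex then opens ethylene oxide with retention of olefin geometry.

**Step 7**
Reactants: 11 (3E)-4-methyl-6-(2,6,6-trimethylcyclohex-1-en-1-yl)hex-3-en-1-ol
Product: 12 2-[(3E)-6-iodo-3-methylhex-3-en-1-yl]-1,3,3-trimethylcyclohex-1-ene
Conditions: I2, PPh3, imidazole, CH2Cl2, 0 °C to rt, dark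
Reagents that add atoms: iodine, [I][I]
Why: Appel‑type iodination converts the primary alcohol into the iodide by SN2 displacement of an alkoxyphosphonium ion without touching either olefin.

**Step 8**
Reactants: 12 2-[(3E)-6-iodo-3-methylhex-3-en-1-yl]-1,3,3-trimethylcyclohex-1-ene (1.1 equiv); 13 ethyl (triphenylphosphoranylidene)acetate
Product: 15 ethyl (5E)-6-methyl-2-(triphenylphosphoranylidene)-8-(2,6,6-trimethylcyclohex-1-en-1-yl)oct-5-enoate, via phosphonium iodide 14 (not isolated)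
Conditions: MeCN, reflux, 48 h; wash the salt with hexane; then 1 M NaOH, CH2Cl2, rt
Reagents that add atoms: none
Why: SN2 C‑alkylation of the stabilised ylide by the primary iodide gives the phosphonium salt, and hydroxide removes its α‑proton to give the α‑substituted stabilised ylide.

**Step 9**
Reactants: 5 (3S)-3-[(tert-butyldimethylsilyl)oxy]-3-(furan-3-yl)propanal; 15 ethyl (5E)-6-methyl-2-(triphenylphosphoranylidene)-8-(2,6,6-trimethylcyclohex-1-en-1-yl)oct-5-enoate (1.2 equiv)
Product: 16 ethyl (2E,5E)-2-{(3S)-3-[(tert-butyldimethylsilyl)oxy]-3-(furan-3-yl)propylidene}-6-methyl-8-(2,6,6-trimethylcyclohex-1-en-1-yl)oct-5-enoate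
Conditions: toluene, 90 °C, 16 h
Reagents that add atoms: none
Why: Wittig olefination with an α‑branched ester‑stabilised ylide is strongly E‑selective, placing the ester trans to the aldehyde‑derived chain as the target requires, and the β‑silyloxy stereocentre is not affected.

**Step 10**
Reactants: 16 ethyl (2E,5E)-2-{(3S)-3-[(tert-butyldimethylsilyl)oxy]-3-(furan-3-yl)propylidene}-6-methyl-8-(2,6,6-trimethylcyclohex-1-en-1-yl)oct-5-enoate
Product: 17 (2E,5E)-2-{(3S)-3-[(tert-butyldimethylsilyl)oxy]-3-(furan-3-yl)propylidene}-6-methyl-8-(2,6,6-trimethylcyclohex-1-en-1-yl)oct-5-en-1-ol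
Conditions: i-Bu2AlH (2.5 equiv), CH2Cl2, −78 °C; aq. potassium sodium tartrate
Reagents that add atoms: none
Why: 1,2‑Reduction of the conjugated ester by the aluminium hydride gives the allylic alcohol with the olefin geometry intact, while furan, silyl ether and isolated olefins are inert.

**Step 11**
Reactants: 17 (2E,5E)-2-{(3S)-3-[(tert-butyldimethylsilyl)oxy]-3-(furan-3-yl)propylidene}-6-methyl-8-(2,6,6-trimethylcyclohex-1-en-1-yl)oct-5-en-1-ol
Product: 19 4-[(1S,3E,7E)-1-[(tert-butyldimethylsilyl)oxy]-4-(hydroxymethyl)-8-methyl-10-(2,6,6-trimethylcyclohex-1-en-1-yl)deca-3,7-dien-1-yl]-5-hydroxyfuran-2(5H)-one (both C5 epimers), via furan endoperoxide 18 (not isolated)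
Conditions: O2, visible light, rose bengal (cat.), i-Pr2NEt (5 equiv), CH2Cl2/MeOH 19:1, −78 °C; stop when the furan is consumed
Reagents that add atoms: dioxygen (as singlet oxygen), O=O
Why: [4+2] cycloaddition of singlet oxygen to the furan outruns the ene reaction of the hindered olefins at −78 °C, and the hindered amine removes the less hindered bridgehead proton (Kornblum–DeLaMare‑type fragmentation), so the carbonyl ends up distal and the hemiacetal proximal to the side chain; the new hemiacetal centre is a mixture that the next step erases.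

**Step 12**
Reactants: 19 4-[(1S,3E,7E)-1-[(tert-butyldimethylsilyl)oxy]-4-(hydroxymethyl)-8-methyl-10-(2,6,6-trimethylcyclohex-1-en-1-yl)deca-3,7-dien-1-yl]-5-hydroxyfuran-2(5H)-one
Product: 21 4-[(1S,3E,7E)-1-[(tert-butyldimethylsilyl)oxy]-4-(hydroxymethyl)-8-methyl-10-(2,6,6-trimethylcyclohex-1-en-1-yl)deca-3,7-dien-1-yl]furan-2(5H)-one, via ring-opened hydroxy acid 20 (not isolated)
Conditions: NaBH4 (1.5 equiv), EtOH, 0 °C, 30 min; then 1 M HCl to pH 3, rt, 30 min
Reagents that add atoms: none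
Why: The γ‑hydroxybutenolide is a masked cis‑formyl acrylate, so borohydride reduces its aldehyde form chemoselectively and acidification closes the γ‑lactone onto the new primary alcohol (reduction–lactonisation) without touching the carbinol stereocentre.

**Step 13**
Reactants: 21 4-[(1S,3E,7E)-1-[(tert-butyldimethylsilyl)oxy]-4-(hydroxymethyl)-8-methyl-10-(2,6,6-trimethylcyclohex-1-en-1-yl)deca-3,7-dien-1-yl]furan-2(5H)-one
Product: 22 4-[(1S,3E,7E)-1-hydroxy-4-(hydroxymethyl)-8-methyl-10-(2,6,6-trimethylcyclohex-1-en-1-yl)deca-3,7-dien-1-yl]furan-2(5H)-one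
Conditions: HF·pyridine, pyridine, THF, 0 °C to rt
Reagents that add atoms: none
Why: Fluoride‑mediated desilylation under buffered, non‑basic conditions spares the base‑sensitive butenolide and frees the S alcohol unchanged.

**Compound list**
1 | ethyl 3-(furan-3-yl)-3-oxopropanoate | CCOC(=O)CC(=O)c1ccoc1 | starting material
2 | ethyl (3S)-3-(furan-3-yl)-3-hydroxypropanoate | CCOC(=O)C[C@H](O)c1ccoc1 | intermediate
3 | ethyl (3S)-3-[(tert-butyldimethylsilyl)oxy]-3-(furan-3-yl)propanoate | CCOC(=O)C[C@H](O[Si](C)(C)C(C)(C)C)c1ccoc1 | intermediate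
4 | (3S)-3-[(tert-butyldimethylsilyl)oxy]-3-(furan-3-yl)propan-1-ol | OCC[C@H](O[Si](C)(C)C(C)(C)C)c1ccoc1 | intermediate
5 | (3S)-3-[(tert-butyldimethylsilyl)oxy]-3-(furan-3-yl)propanal | O=CC[C@H](O[Si](C)(C)C(C)(C)C)c1ccoc1 | intermediate
6 | 4-(2,6,6-trimethylcyclohex-1-en-1-yl)butan-2-one (dihydro-β-ionone) | CC(=O)CCC1=C(C)CCCC1(C)C | starting material
7 | diethyl 4-(2,6,6-trimethylcyclohex-1-en-1-yl)but-1-en-2-yl phosphate (enol phosphate) | C=C(CCC1=C(C)CCCC1(C)C)OP(=O)(OCC)OCC | intermediate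
8 | 2-(but-3-yn-1-yl)-1,3,3-trimethylcyclohex-1-ene | C#CCCC1=C(C)CCCC1(C)C | intermediate
9 | dimethyl[(1E)-2-methyl-4-(2,6,6-trimethylcyclohex-1-en-1-yl)but-1-en-1-yl]alane (alkenylalane) | C[Al](C)/C=C(C)/CCC1=C(C)CCCC1(C)C | intermediate
10 | lithium butyl(dimethyl)[(1E)-2-methyl-4-(2,6,6-trimethylcyclohex-1-en-1-yl)but-1-en-1-yl]aluminate | [Li+].CCCC[Al-](C)(C)/C=C(C)/CCC1=C(C)CCCC1(C)C | intermediate
11 | (3E)-4-methyl-6-(2,6,6-trimethylcyclohex-1-en-1-yl)hex-3-en-1-ol | OCC/C=C(C)/CCC1=C(C)CCCC1(C)C | intermediate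
12 | 2-[(3E)-6-iodo-3-methylhex-3-en-1-yl]-1,3,3-trimethylcyclohex-1-ene | ICC/C=C(C)/CCC1=C(C)CCCC1(C)C | intermediate
13 | ethyl (triphenylphosphoranylidene)acetate | CCOC(=O)C=P(c1ccccc1)(c1ccccc1)c1ccccc1 | starting material
14 | [(5E)-1-ethoxy-6-methyl-1-oxo-8-(2,6,6-trimethylcyclohex-1-en-1-yl)oct-5-en-2-yl]triphenylphosphonium iodide (racemic at C2) | CCOC(=O)C(CC/C=C(C)/CCC1=C(C)CCCC1(C)C)[P+](c1ccccc1)(c1ccccc1)c1ccccc1.[I-] | intermediate
15 | ethyl (5E)-6-methyl-2-(triphenylphosphoranylidene)-8-(2,6,6-trimethylcyclohex-1-en-1-yl)oct-5-enoate | CCOC(=O)C(CC/C=C(C)/CCC1=C(C)CCCC1(C)C)=P(c1ccccc1)(c1ccccc1)c1ccccc1 | intermediate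
16 | ethyl (2E,5E)-2-{(3S)-3-[(tert-butyldimethylsilyl)oxy]-3-(furan-3-yl)propylidene}-6-methyl-8-(2,6,6-trimethylcyclohex-1-en-1-yl)oct-5-enoate | CC1=C(CC/C(C)=C/CC/C(=C\C[C@H](O[Si](C)(C)C(C)(C)C)c2ccoc2)C(=O)OCC)C(C)(C)CCC1 | intermediate
17 | (2E,5E)-2-{(3S)-3-[(tert-butyldimethylsilyl)oxy]-3-(furan-3-yl)propylidene}-6-methyl-8-(2,6,6-trimethylcyclohex-1-en-1-yl)oct-5-en-1-ol | CC1=C(CC/C(C)=C/CC/C(=C\C[C@H](O[Si](C)(C)C(C)(C)C)c2ccoc2)CO)C(C)(C)CCC1 | intermediate
18 | 5-[(1S,3E,7E)-1-[(tert-butyldimethylsilyl)oxy]-4-(hydroxymethyl)-8-methyl-10-(2,6,6-trimethylcyclohex-1-en-1-yl)deca-3,7-dien-1-yl]-2,3,7-trioxabicyclo[2.2.1]hept-5-ene (furan endoperoxide, bridgehead diastereomers) | CC1=C(CC/C(C)=C/CC/C(=C\C[C@H](O[Si](C)(C)C(C)(C)C)C2=CC3OOC2O3)CO)C(C)(C)CCC1 | intermediate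
19 | 4-[(1S,3E,7E)-1-[(tert-butyldimethylsilyl)oxy]-4-(hydroxymethyl)-8-methyl-10-(2,6,6-trimethylcyclohex-1-en-1-yl)deca-3,7-dien-1-yl]-5-hydroxyfuran-2(5H)-one (both C5 epimers) | CC1=C(CC/C(C)=C/CC/C(=C\C[C@H](O[Si](C)(C)C(C)(C)C)C2=CC(=O)OC2O)CO)C(C)(C)CCC1 | intermediate
20 | (2E,4S,6E,10E)-4-[(tert-butyldimethylsilyl)oxy]-3,7-bis(hydroxymethyl)-11-methyl-13-(2,6,6-trimethylcyclohex-1-en-1-yl)trideca-2,6,10-trienoic acid (CO2H cis to CH2OH; sodium carboxylate in the flask) | CC1=C(CC/C(C)=C/CC/C(=C\C[C@H](O[Si](C)(C)C(C)(C)C)/C(CO)=C/C(O)=O)CO)C(C)(C)CCC1 | intermediate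
21 | 4-[(1S,3E,7E)-1-[(tert-butyldimethylsilyl)oxy]-4-(hydroxymethyl)-8-methyl-10-(2,6,6-trimethylcyclohex-1-en-1-yl)deca-3,7-dien-1-yl]furan-2(5H)-one | CC1=C(CC/C(C)=C/CC/C(=C\C[C@H](O[Si](C)(C)C(C)(C)C)C2=CC(=O)OC2)CO)C(C)(C)CCC1 | intermediate
22 | 4-[(1S,3E,7E)-1-hydroxy-4-(hydroxymethyl)-8-methyl-10-(2,6,6-trimethylcyclohex-1-en-1-yl)deca-3,7-dien-1-yl]furan-2(5H)-one | CC1=C(CC/C(C)=C/CC/C(=C\C[C@H](O)C2=CC(=O)OC2)CO)C(C)(C)CCC1 | target

**Totals**
Total step count: 13. Longest linear sequence: 9 steps (steps 5–13 from 6, or steps 1–4 and 9–13 from 1).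

**Three steps most likely to fail**

Step 6 (one‑pot carboalumination, ate‑complex formation and epoxide opening). The alanate may open ethylene oxide poorly. The fallback sets out from alkyne 8 and comes back at alcohol 11. The same carboalumination (via 9) is quenched with I2 to give the isolable vinyl iodide 2-[(3E)-4-iodo-3-methylbut-3-en-1-yl]-1,3,3-trimethylcyclohex-1-ene F1. Iodine–lithium exchange (t-BuLi, Et2O, −78 °C) then gives the alkenyllithium [(1E)-2-methyl-4-(2,6,6-trimethylcyclohex-1-en-1-yl)but-1-en-1-yl]lithium F2, which opens ethylene oxide in the presence of BF3·OEt2 to give 11.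

Step 8 (alkylation of a stabilised ylide with an unactivated primary iodide). The alkylation may be sluggish, or the salt may lose its ester on prolonged heating. The fallback sets out from iodide 12 and comes back at enoate 16. The sodium salt of triethyl phosphonoacetate (NaH, DMF, 60 °C) is alkylated with 12 to give the phosphonate ethyl (5E)-2-(diethoxyphosphoryl)-6-methyl-8-(2,6,6-trimethylcyclohex-1-en-1-yl)oct-5-enoate F3. Horner–Wadsworth–Emmons olefination of F3 with aldehyde 5 (LiCl, DBU, MeCN, rt) gives 16; this is less E‑selective than the Wittig reaction, so the minor Z isomer is removed by chromatography.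

Step 11 (singlet oxygen in the presence of a tetrasubstituted and two trisubstituted olefins). Ene reaction of the olefins or the wrong regiochemistry of endoperoxide opening could intervene. The fallback sets out from furan 17 and comes back at butenolide 21, by‑passing 19 and step 12. Iridium‑catalysed C–H borylation ([Ir(OMe)(cod)]2, 4,4'-di-tert-butyl-2,2'-bipyridine, excess B2pin2, THF, 50 °C) at the unhindered furan α‑position gives the boronate 2-{4-[(1S,3E,7E)-1-[(tert-butyldimethylsilyl)oxy]-4-(hydroxymethyl)-8-methyl-10-(2,6,6-trimethylcyclohex-1-en-1-yl)deca-3,7-dien-1-yl]furan-2-yl}-4,4,5,5-tetramethyl-1,3,2-dioxaborolane F4. Oxidation of the C–B bond (NaBO3·4H2O, THF/H2O, rt) gives the hydroxyfuran 4-[(1S,3E,7E)-1-[(tert-butyldimethylsilyl)oxy]-4-(hydroxymethyl)-8-methyl-10-(2,6,6-trimethylcyclohex-1-en-1-yl)deca-3,7-dien-1-yl]furan-2-ol F5, which tautomerises (cat. Et3N) to 21.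

**Further compounds**
F1 | step 6 | 2-[(3E)-4-iodo-3-methylbut-3-en-1-yl]-1,3,3-trimethylcyclohex-1-ene | I/C=C(C)/CCC1=C(C)CCCC1(C)C
F2 | step 6 | [(1E)-2-methyl-4-(2,6,6-trimethylcyclohex-1-en-1-yl)but-1-en-1-yl]lithium | [Li]/C=C(C)/CCC1=C(C)CCCC1(C)C
F3 | step 8 | ethyl (5E)-2-(diethoxyphosphoryl)-6-methyl-8-(2,6,6-trimethylcyclohex-1-en-1-yl)oct-5-enoate | CCOC(=O)C(CC/C=C(C)/CCC1=C(C)CCCC1(C)C)P(=O)(OCC)OCC
F4 | step 11 | 2-{4-[(1S,3E,7E)-1-[(tert-butyldimethylsilyl)oxy]-4-(hydroxymethyl)-8-methyl-10-(2,6,6-trimethylcyclohex-1-en-1-yl)deca-3,7-dien-1-yl]furan-2-yl}-4,4,5,5-tetramethyl-1,3,2-dioxaborolane | CC1=C(CC/C(C)=C/CC/C(=C\C[C@H](O[Si](C)(C)C(C)(C)C)c2coc(B3OC(C)(C)C(C)(C)O3)c2)CO)C(C)(C)CCC1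
F5 | step 11 | 4-[(1S,3E,7E)-1-[(tert-butyldimethylsilyl)oxy]-4-(hydroxymethyl)-8-methyl-10-(2,6,6-trimethylcyclohex-1-en-1-yl)deca-3,7-dien-1-yl]furan-2-ol | CC1=C(CC/C(C)=C/CC/C(=C\C[C@H](O[Si](C)(C)C(C)(C)C)c2coc(O)c2)CO)C(C)(C)CCC1
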